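**Retrosynthetic overview**

- Target 22 comes from hexadecamethyl ether 21 by cleavage of sixteen methyl ethers with BBr3, and 21 comes from hexabromide 20 by sixfold copper-catalysed methoxylation.
- The plan rests on three carbons: carbon 1 of ring A, carbon 4 of ring B and carbon 4 of ring D. Each carries a bridging ether oxygen, stands between two oxygenated carbons (2 and 6 of ring A, 3 and 5 of ring B, 3 and 5 of ring D) and lies para to a further oxygen; these six flanking oxygens are introduced as bromines.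
- Rings A, B and D each enter as 3,5-dibromo-4-fluorobenzaldehyde 2: SNAr at the fluoride, then Baeyer–Villiger oxidation of the formyl group to the para hydroxyl.
- Rings E and C enter as 2-fluoro-3,4,5-trimethoxybenzaldehyde 4 (SNAr ortho to formyl, then Baeyer–Villiger oxidation); ring F is 3,4,5-trimethoxyphenol 3.
- No ring is formed: six bought benzene rings are joined in the order F, E, D, C, B, A.

Key step: step 13

Remark: the rings are lettered along the chain A–O–B–O–C–O–D–O–E–O–F. Ring A is numbered from its bridging oxygen (carbon 1). Rings B, C, D, E and F are numbered from the carbon whose oxygen points towards ring A (carbon 1); the oxygen towards ring F then sits on carbon 4 of rings B and D and on carbon 6 of rings C and E.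
Remark: 2-fluoro-3,4,5-trimethoxybenzaldehyde 4 is assumed to be a purchasable building block.
Remark: the hydroxyl at carbon 4 of ring A is capped as a methyl ether (step 12) before the copper step, so that no phenoxide can bind copper or couple with an aryl bromide. The last step then removes sixteen methyl groups.

**Route**

Step 1
Reactants: 1 4-fluorobenzaldehyde
Product: 2 3,5-dibromo-4-fluorobenzaldehyde
Conditions: NBS (2.4 equiv), conc. H2SO4, 60 °C
Reagents that add atoms: N-bromosuccinimide, O=C1CCC(=O)N1Br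
Why: Electrophilic aromatic bromination in strong acid; fluorine directs ortho and formyl directs meta, so both bromines can only enter at carbons 3 and 5.

Step 2
Reactants: 3 3,4,5-trimethoxyphenol; 4 2-fluoro-3,4,5-trimethoxybenzaldehyde
Product: 5 E–F aldehyde 3,4,5-trimethoxy-2-(3,4,5-trimethoxyphenoxy)benzaldehyde
Conditions: Cs2CO3, DMSO, 120 °C, argon
Reagents that add atoms: none
Why: Nucleophilic aromatic substitution (SNAr), in which the ortho formyl group stabilises the Meisenheimer adduct, fluoride is the best leaving group and the electron-rich, unhindered phenoxide of 3 is a strong nucleophile; this forms the ether between carbon 6 of ring E and carbon 1 of ring F.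

Step 3
Reactants: 5 E–F aldehyde
Product: 7 E–F phenol 3,4,5-trimethoxy-2-(3,4,5-trimethoxyphenoxy)phenol, via E–F aryl formate 6 (not isolated)
Conditions: mCPBA (1.2 equiv), CH2Cl2, 0 °C to rt; aq. NaHCO3 wash; then K2CO3 (cat.), MeOH, rt
Reagents that add atoms: 3-chloroperbenzoic acid (mCPBA), OOC(=O)c1cccc(Cl)c1
Why: Baeyer–Villiger oxidation of an aryl aldehyde, in which the oxygen-rich ring E with its ortho aryloxy group migrates in the Criegee adduct in preference to hydride; methanolysis of the formate frees the hydroxyl at carbon 1 of ring E.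

Step 4
Reactants: 7 E–F phenol; 2 3,5-dibromo-4-fluorobenzaldehyde
Product: 8 D–E–F aldehyde 3,5-dibromo-4-[3,4,5-trimethoxy-2-(3,4,5-trimethoxyphenoxy)phenoxy]benzaldehyde
Conditions: K2CO3, DMF, 80 °C, argon
Reagents that add atoms: none
Why: SNAr at the fluoride, which is para to formyl and flanked by two inductively withdrawing bromines, while the bromines are meta to formyl and are not displaced; the hindered ether from carbon 1 of ring E to carbon 4 of ring D thus forms before its flanking oxygens exist.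

Step 5
Reactants: 8 D–E–F aldehyde
Product: 10 D–E–F phenol 3,5-dibromo-4-[3,4,5-trimethoxy-2-(3,4,5-trimethoxyphenoxy)phenoxy]phenol, via D–E–F aryl formate 9 (not isolated)
Conditions: mCPBA (1.3 equiv), CH2Cl2, reflux; aq. NaHCO3 wash; then K2CO3 (cat.), MeOH, rt
Reagents that add atoms: 3-chloroperbenzoic acid (mCPBA), OOC(=O)c1cccc(Cl)c1
Why: Baeyer–Villiger oxidation, in which the para aryloxy oxygen should make the aryl group migrate rather than hydride, as in other brominated aryloxybenzaldehydes; methanolysis of the formate gives the hydroxyl at carbon 1 of ring D.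

Step 6
Reactants: 10 D–E–F phenol; 4 2-fluoro-3,4,5-trimethoxybenzaldehyde
Product: 11 C–D–E–F aldehyde 2-{3,5-dibromo-4-[3,4,5-trimethoxy-2-(3,4,5-trimethoxyphenoxy)phenoxy]phenoxy}-3,4,5-trimethoxybenzaldehyde
Conditions: Cs2CO3, DMSO, 130 °C, argon
Reagents that add atoms: none
Why: SNAr ortho to the formyl group of 4 by the ring D phenoxide, which has no ortho substituent, forming the ether from carbon 6 of ring C to carbon 1 of ring D; the aryl bromides of ring D are inert without a metal catalyst.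

Step 7
Reactants: 11 C–D–E–F aldehyde
Product: 13 C–D–E–F phenol 2-{3,5-dibromo-4-[3,4,5-trimethoxy-2-(3,4,5-trimethoxyphenoxy)phenoxy]phenoxy}-3,4,5-trimethoxyphenol, via C–D–E–F aryl formate 12 (not isolated)
Conditions: mCPBA (1.2 equiv), CH2Cl2, 0 °C to rt; aq. NaHCO3 wash; then K2CO3 (cat.), MeOH, rt
Reagents that add atoms: 3-chloroperbenzoic acid (mCPBA), OOC(=O)c1cccc(Cl)c1
Why: Baeyer–Villiger oxidation on the electron-rich trimethoxylated ring C with an ortho aryloxy group, where aryl migration is strongly favoured; methanolysis frees the hydroxyl at carbon 1 of ring C.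

Step 8
Reactants: 13 C–D–E–F phenol; 2 3,5-dibromo-4-fluorobenzaldehyde
Product: 14 B–C–D–E–F aldehyde (3,5-dibromo-4-aryloxybenzaldehyde whose aryloxy oxygen is the phenol oxygen of 13; formyl on ring B; two bromines each on rings B and D)
Conditions: K2CO3, DMF, 80 °C, argon
Reagents that add atoms: none
Why: SNAr as in step 4, the ring C phenoxide displacing the fluoride para to formyl to form the ether from carbon 1 of ring C to carbon 4 of ring B.

Step 9
Reactants: 14 B–C–D–E–F aldehyde
Product: 16 B–C–D–E–F phenol (hydroxyl at carbon 1 of ring B in place of the formyl group of 14), via B–C–D–E–F aryl formate 15 (not isolated)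
Conditions: mCPBA (1.3 equiv), CH2Cl2, reflux; aq. NaHCO3 wash; then K2CO3 (cat.), MeOH, rt
Reagents that add atoms: 3-chloroperbenzoic acid (mCPBA), OOC(=O)c1cccc(Cl)c1
Why: Baeyer–Villiger oxidation with aryl migration supported by the para aryloxy oxygen, as in step 5, followed by formate methanolysis.

Step 10
Reactants: 16 B–C–D–E–F phenol; 2 3,5-dibromo-4-fluorobenzaldehyde
Product: 17 hexamer aldehyde (formyl at carbon 4 of ring A; two bromines each on rings A, B and D; rings C, E and F trimethoxylated)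
Conditions: K2CO3, DMF, 80 °C, argon
Reagents that add atoms: none
Why: SNAr of the unhindered ring B phenoxide on the activated fluoride of 2, forming the ether from carbon 1 of ring B to carbon 1 of ring A and completing the hexamer chain.

Step 11
Reactants: 17 hexamer aldehyde
Product: 19 hexabromo hexamer phenol (free hydroxyl at carbon 4 of ring A), via hexamer aryl formate 18 (not isolated)
Conditions: mCPBA (1.3 equiv), CH2Cl2, reflux; aq. NaHCO3 wash; then K2CO3 (cat.), MeOH, rt
Reagents that add atoms: 3-chloroperbenzoic acid (mCPBA), OOC(=O)c1cccc(Cl)c1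
Why: Baeyer–Villiger oxidation as in steps 5 and 9, then formate methanolysis to the hydroxyl at carbon 4 of ring A.

Step 12
Reactants: 19 hexabromo hexamer phenol
Product: 20 hexabromo hexamer methyl ether (methoxy at carbon 4 of ring A; bromine at carbons 2 and 6 of ring A, 3 and 5 of ring B, 3 and 5 of ring D; ten methoxy groups in all)
Conditions: MeI, K2CO3, acetone, 50 °C
Reagents that add atoms: iodomethane, CI
Why: Williamson ether synthesis on the only acidic hydroxyl, which is unhindered; this removes the phenoxide before the copper step.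

Step 13
Reactants: 20 hexabromo hexamer methyl ether
Product: 21 hexamer hexadecamethyl ether (each of the six C–Br bonds of 20 replaced by C–OMe)
Conditions: NaOMe (large excess), CuI (cat.), DMF–MeOH, 110 °C, sealed vessel, argon
Reagents that add atoms: sodium methoxide, C[O-].[Na+]
Why: CuI and NaOMe give CuOMe with univalent copper, which inserts into a C–Br bond to give an aryl copper methoxide bromide with trivalent copper, and this eliminates the aryl methyl ether and returns univalent copper; six turns of the cycle form the C–OMe bonds at carbons 2 and 6 of ring A, 3 and 5 of ring B and 3 and 5 of ring D. The closest known reaction type is the copper-catalysed methoxylation of ortho-oxygenated dibromoarenes with NaOMe, as in the conversion of 3,5-dibromo-4-hydroxybenzaldehyde into syringaldehyde. No ring is closed and no stereocentre is formed. The step needs complete exchange at all six sites without hydrodebromination and without cleavage of the five diaryl ethers. All six bromines have the same surroundings (one neighbouring aryloxy carbon and one neighbouring CH), and methoxide is small enough to enter beside the diaryl ether oxygen. Each brominated ring carries an oxygen donor para to its hindered diaryl ether carbon, which keeps methoxide from attacking there by addition–elimination, so that only the copper-mediated exchange at C–Br should take place.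

Step 14
Reactants: 21 hexamer hexadecamethyl ether
Product: 22 target hexamer (CNP0114537.0), sixteen free hydroxyls
Conditions: BBr3 (excess), CH2Cl2, −78 °C to rt; then MeOH–H2O, 0 °C, argon
Reagents that add atoms: none
Why: Lewis acid cleavage of aryl methyl ethers by BBr3, in which bromide attacks the methyl group of the boron-bound ether; the diaryl ether C–O bonds offer no alkyl carbon for attack and remain intact, and hydrolysis of the aryl borates frees the sixteen phenols.

**Compound list**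

1 | 4-fluorobenzaldehyde | O=Cc1ccc(F)cc1 | starting material
2 | 3,5-dibromo-4-fluorobenzaldehyde | O=Cc1cc(Br)c(F)c(Br)c1 | intermediate
3 | 3,4,5-trimethoxyphenol | COc1cc(O)cc(OC)c1OC | starting material
4 | 2-fluoro-3,4,5-trimethoxybenzaldehyde | COc1cc(C=O)c(F)c(OC)c1OC | starting material
5 | E–F aldehyde, 3,4,5-trimethoxy-2-(3,4,5-trimethoxyphenoxy)benzaldehyde | O=Cc1cc(OC)c(OC)c(OC)c1Oc1cc(OC)c(OC)c(OC)c1 | intermediate
6 | E–F aryl formate, 3,4,5-trimethoxy-2-(3,4,5-trimethoxyphenoxy)phenyl formate | O=COc1cc(OC)c(OC)c(OC)c1Oc1cc(OC)c(OC)c(OC)c1 | intermediate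
7 | E–F phenol, 3,4,5-trimethoxy-2-(3,4,5-trimethoxyphenoxy)phenol | Oc1cc(OC)c(OC)c(OC)c1Oc1cc(OC)c(OC)c(OC)c1 | intermediate
8 | D–E–F aldehyde, 3,5-dibromo-4-[3,4,5-trimethoxy-2-(3,4,5-trimethoxyphenoxy)phenoxy]benzaldehyde | O=Cc1cc(Br)c(Oc2cc(OC)c(OC)c(OC)c2Oc2cc(OC)c(OC)c(OC)c2)c(Br)c1 | intermediate
9 | D–E–F aryl formate (formate ester of 10) | O=COc1cc(Br)c(Oc2cc(OC)c(OC)c(OC)c2Oc2cc(OC)c(OC)c(OC)c2)c(Br)c1 | intermediate
10 | D–E–F phenol, 3,5-dibromo-4-[3,4,5-trimethoxy-2-(3,4,5-trimethoxyphenoxy)phenoxy]phenol | Oc1cc(Br)c(Oc2cc(OC)c(OC)c(OC)c2Oc2cc(OC)c(OC)c(OC)c2)c(Br)c1 | intermediate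
11 | C–D–E–F aldehyde, 2-{3,5-dibromo-4-[3,4,5-trimethoxy-2-(3,4,5-trimethoxyphenoxy)phenoxy]phenoxy}-3,4,5-trimethoxybenzaldehyde | O=Cc1cc(OC)c(OC)c(OC)c1Oc1cc(Br)c(Oc2cc(OC)c(OC)c(OC)c2Oc2cc(OC)c(OC)c(OC)c2)c(Br)c1 | intermediate
12 | C–D–E–F aryl formate (formate ester of 13) | O=COc1cc(OC)c(OC)c(OC)c1Oc1cc(Br)c(Oc2cc(OC)c(OC)c(OC)c2Oc2cc(OC)c(OC)c(OC)c2)c(Br)c1 | intermediate
13 | C–D–E–F phenol, 2-{3,5-dibromo-4-[3,4,5-trimethoxy-2-(3,4,5-trimethoxyphenoxy)phenoxy]phenoxy}-3,4,5-trimethoxyphenol | Oc1cc(OC)c(OC)c(OC)c1Oc1cc(Br)c(Oc2cc(OC)c(OC)c(OC)c2Oc2cc(OC)c(OC)c(OC)c2)c(Br)c1 | intermediate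
14 | B–C–D–E–F aldehyde (formyl on ring B; two bromines each on rings B and D) | O=Cc1cc(Br)c(Oc2cc(OC)c(OC)c(OC)c2Oc2cc(Br)c(Oc3cc(OC)c(OC)c(OC)c3Oc3cc(OC)c(OC)c(OC)c3)c(Br)c2)c(Br)c1 | intermediate
15 | B–C–D–E–F aryl formate (formate ester of 16) | O=COc1cc(Br)c(Oc2cc(OC)c(OC)c(OC)c2Oc2cc(Br)c(Oc3cc(OC)c(OC)c(OC)c3Oc3cc(OC)c(OC)c(OC)c3)c(Br)c2)c(Br)c1 | intermediate
16 | B–C–D–E–F phenol (hydroxyl at carbon 1 of ring B) | Oc1cc(Br)c(Oc2cc(OC)c(OC)c(OC)c2Oc2cc(Br)c(Oc3cc(OC)c(OC)c(OC)c3Oc3cc(OC)c(OC)c(OC)c3)c(Br)c2)c(Br)c1 | intermediate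
17 | hexamer aldehyde (formyl at carbon 4 of ring A; two bromines each on rings A, B and D) | O=Cc1cc(Br)c(Oc2cc(Br)c(Oc3cc(OC)c(OC)c(OC)c3Oc3cc(Br)c(Oc4cc(OC)c(OC)c(OC)c4Oc4cc(OC)c(OC)c(OC)c4)c(Br)c3)c(Br)c2)c(Br)c1 | intermediate
18 | hexamer aryl formate (formate ester of 19) | O=COc1cc(Br)c(Oc2cc(Br)c(Oc3cc(OC)c(OC)c(OC)c3Oc3cc(Br)c(Oc4cc(OC)c(OC)c(OC)c4Oc4cc(OC)c(OC)c(OC)c4)c(Br)c3)c(Br)c2)c(Br)c1 | intermediate
19 | hexabromo hexamer phenol (free hydroxyl at carbon 4 of ring A) | Oc1cc(Br)c(Oc2cc(Br)c(Oc3cc(OC)c(OC)c(OC)c3Oc3cc(Br)c(Oc4cc(OC)c(OC)c(OC)c4Oc4cc(OC)c(OC)c(OC)c4)c(Br)c3)c(Br)c2)c(Br)c1 | intermediate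
20 | hexabromo hexamer methyl ether (methoxy at carbon 4 of ring A) | COc1cc(Br)c(Oc2cc(Br)c(Oc3cc(OC)c(OC)c(OC)c3Oc3cc(Br)c(Oc4cc(OC)c(OC)c(OC)c4Oc4cc(OC)c(OC)c(OC)c4)c(Br)c3)c(Br)c2)c(Br)c1 | intermediate
21 | hexamer hexadecamethyl ether | COc1cc(OC)c(Oc2cc(OC)c(Oc3cc(OC)c(OC)c(OC)c3Oc3cc(OC)c(Oc4cc(OC)c(OC)c(OC)c4Oc4cc(OC)c(OC)c(OC)c4)c(OC)c3)c(OC)c2)c(OC)c1 | intermediate
22 | target hexamer CNP0114537.0 | Oc1cc(O)c(Oc2cc(O)c(Oc3cc(O)c(O)c(O)c3Oc3cc(O)c(Oc4cc(O)c(O)c(O)c4Oc4cc(O)c(O)c(O)c4)c(O)c3)c(O)c2)c(O)c1 | target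

**Step count**

Total steps: 14. Longest linear sequence: 13 steps (steps 2 to 14, from 3 and 4); step 1 is a side branch that supplies 2.

**Steps most likely to fail**

1. Step 13 (sixfold methoxylation). The exchange may stall at partly brominated stages, or bromine may be lost reductively through a copper hydride formed from methoxide. Either process would leave under-oxygenated congeners that are hard to separate from 21.
Fallback, setting out from 10 and coming back at 21: the exchange is done ring by ring, so that copper never has to replace more than two bromines on one substrate. The two bromines of 10 are exchanged first (NaOMe, CuI, DMF–MeOH, 110 °C) to give the ring D dimethoxy trimer phenol F1. SNAr of F1 on 4 (Cs2CO3, DMSO, 120 °C) should give the tetramer aldehyde F2, and Baeyer–Villiger oxidation (mCPBA, CH2Cl2; then K2CO3, MeOH) leads through the tetramer formate F3 to the tetramer phenol F4. SNAr of F4 on 2 (K2CO3, DMF, 80 °C) gives the ring B dibromo pentamer aldehyde F5, which is oxidised through the pentamer formate F6 to the dibromo pentamer phenol F7, and F7 is methoxylated to the ring B dimethoxy pentamer phenol F8. SNAr of F8 on 2 gives the ring A dibromo hexamer aldehyde F9, which is oxidised through the hexamer formate F10 to the dibromo hexamer phenol F11 and then methylated (MeI, K2CO3, acetone) to the dibromo hexamer methyl ether F12. A last twofold methoxylation of F12 gives 21.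

2. Step 6 (SNAr on the donor-laden fluoroaldehyde 4). Fluoride displacement may be too slow, because the methoxy groups on the fluorinated ring destabilise the Meisenheimer adduct and the dibromophenoxide of 10 is a weak nucleophile. Prolonged heating would then erode the aldehyde.
Fallback, setting out from 10 and coming back at 11: the SNAr is replaced by a copper-catalysed Ullmann ether coupling. 3,4,5-Trimethoxybenzaldehyde is iodinated (NIS, CF3CO2H, MeCN) to 2-iodo-3,4,5-trimethoxybenzaldehyde F13. F13 is then coupled with 10 (CuI, picolinic acid, K3PO4, DMSO, 80 °C); the iodide ortho to formyl should react well before the unactivated ring D bromides, giving 11.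

3. Step 5 (Baeyer–Villiger oxidation on the dibrominated ring, which recurs in steps 9 and 11). Hydride may migrate instead of the electron-poorer dibromoaryl group, diverting material to the benzoic acid, and the peracid may over-oxidise the electron-rich rings E and F.
Fallback, setting out from 7 and coming back at 10: a nitro group serves as the SNAr activator and a diazonium salt as the hydroxyl precursor. SNAr of 7 on 1,3-dibromo-2-fluoro-5-nitrobenzene (K2CO3, DMF, rt) should give the nitro diaryl ether F14. Reduction (Fe, NH4Cl, EtOH–H2O, 70 °C) gives the aniline F15 with the bromines intact. Diazotisation (NaNO2, aq. H2SO4–MeCN, 0 °C) gives the diazonium hydrogensulfate F16, which is hydroxylated at once (Cu2O, Cu(NO3)2, H2O, rt) to 10. The same variant would serve rings B and A.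

**Further compounds**

F1 | step 13 | ring D dimethoxy trimer phenol | Oc1cc(OC)c(Oc2cc(OC)c(OC)c(OC)c2Oc2cc(OC)c(OC)c(OC)c2)c(OC)c1
F2 | step 13 | tetramer aldehyde | O=Cc1cc(OC)c(OC)c(OC)c1Oc1cc(OC)c(Oc2cc(OC)c(OC)c(OC)c2Oc2cc(OC)c(OC)c(OC)c2)c(OC)c1
F3 | step 13 | tetramer formate | O=COc1cc(OC)c(OC)c(OC)c1Oc1cc(OC)c(Oc2cc(OC)c(OC)c(OC)c2Oc2cc(OC)c(OC)c(OC)c2)c(OC)c1
F4 | step 13 | tetramer phenol | Oc1cc(OC)c(OC)c(OC)c1Oc1cc(OC)c(Oc2cc(OC)c(OC)c(OC)c2Oc2cc(OC)c(OC)c(OC)c2)c(OC)c1
F5 | step 13 | ring B dibromo pentamer aldehyde | O=Cc1cc(Br)c(Oc2cc(OC)c(OC)c(OC)c2Oc2cc(OC)c(Oc3cc(OC)c(OC)c(OC)c3Oc3cc(OC)c(OC)c(OC)c3)c(OC)c2)c(Br)c1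
F6 | step 13 | pentamer formate | O=COc1cc(Br)c(Oc2cc(OC)c(OC)c(OC)c2Oc2cc(OC)c(Oc3cc(OC)c(OC)c(OC)c3Oc3cc(OC)c(OC)c(OC)c3)c(OC)c2)c(Br)c1
F7 | step 13 | dibromo pentamer phenol | Oc1cc(Br)c(Oc2cc(OC)c(OC)c(OC)c2Oc2cc(OC)c(Oc3cc(OC)c(OC)c(OC)c3Oc3cc(OC)c(OC)c(OC)c3)c(OC)c2)c(Br)c1
F8 | step 13 | ring B dimethoxy pentamer phenol | Oc1cc(OC)c(Oc2cc(OC)c(OC)c(OC)c2Oc2cc(OC)c(Oc3cc(OC)c(OC)c(OC)c3Oc3cc(OC)c(OC)c(OC)c3)c(OC)c2)c(OC)c1
F9 | step 13 | ring A dibromo hexamer aldehyde | O=Cc1cc(Br)c(Oc2cc(OC)c(Oc3cc(OC)c(OC)c(OC)c3Oc3cc(OC)c(Oc4cc(OC)c(OC)c(OC)c4Oc4cc(OC)c(OC)c(OC)c4)c(OC)c3)c(OC)c2)c(Br)c1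
F10 | step 13 | hexamer formate | O=COc1cc(Br)c(Oc2cc(OC)c(Oc3cc(OC)c(OC)c(OC)c3Oc3cc(OC)c(Oc4cc(OC)c(OC)c(OC)c4Oc4cc(OC)c(OC)c(OC)c4)c(OC)c3)c(OC)c2)c(Br)c1
F11 | step 13 | dibromo hexamer phenol | Oc1cc(Br)c(Oc2cc(OC)c(Oc3cc(OC)c(OC)c(OC)c3Oc3cc(OC)c(Oc4cc(OC)c(OC)c(OC)c4Oc4cc(OC)c(OC)c(OC)c4)c(OC)c3)c(OC)c2)c(Br)c1
F12 | step 13 | dibromo hexamer methyl ether | COc1cc(Br)c(Oc2cc(OC)c(Oc3cc(OC)c(OC)c(OC)c3Oc3cc(OC)c(Oc4cc(OC)c(OC)c(OC)c4Oc4cc(OC)c(OC)c(OC)c4)c(OC)c3)c(OC)c2)c(Br)c1
F13 | step 6 | 2-iodo-3,4,5-trimethoxybenzaldehyde | COc1cc(C=O)c(I)c(OC)c1OC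
F14 | step 5 | nitro diaryl ether | O=[N+]([O-])c1cc(Br)c(Oc2cc(OC)c(OC)c(OC)c2Oc2cc(OC)c(OC)c(OC)c2)c(Br)c1
F15 | step 5 | aniline | Nc1cc(Br)c(Oc2cc(OC)c(OC)c(OC)c2Oc2cc(OC)c(OC)c(OC)c2)c(Br)c1
F16 | step 5 | diazonium hydrogensulfate | N#[N+]c1cc(Br)c(Oc2cc(OC)c(OC)c(OC)c2Oc2cc(OC)c(OC)c(OC)c2)c(Br)c1.OS(=O)(=O)[O-]
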